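**Analysis of the target**

The target is a halogenated chamigrane-type spiro[5.5]undecane. Ring B consists of C1–C5 and the spiro carbon C6; ring A consists of C6–C11. Ring A is a cross-conjugated dienone: C7 carries an exocyclic methylene, C8 is the carbonyl, C9=C10 is a β-bromoenone with bromine on C10, and C11 is a gem-dimethyl carbon. Ring B carries a secondary bromide at C2 and a methyl-bearing tertiary chloride at C3. The three stereocentres are (2S,3S,6S): Br and Cl are trans (both equatorial in the favoured chair, C3-methyl axial), and at C6 the CMe2 carbon C11 is cis to C2–Br and equatorial on ring B, with C7 axial. The sensitive groups are the exo-methylene enone (a Michael acceptor), the β-bromoenone (addition–elimination with nucleophiles), the tertiary chloride next to a bromide (ionization, E2) and the secondary bromide. The difficulties are the quaternary C6 next to the quaternary C11, the absolute configuration of a vicinal bromochloride that has no oxygen handle, and bromine on the hindered C10 terminus of the C8–C10 unit. The strategy rests on one feature: ring B is a C1–C5 chain that holds both halogen stereocentres and can be closed on C6, and C6 is α to C7 when C7 is a carboxyl carbon, so an ester enolate already carrying the C11–C10–C9 arm can be alkylated twice.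

**Retrosynthetic reasoning**

From 24 the exocyclic C7 methylene is removed first, giving bromoenone 21. This is the most reactive group of the target and is put on last, by α′-aminomethylation and elimination. C7 is the only enolizable position of 21, so no regiochemical question arises.

Ring A of 21 is opened at C8–C9, via allylic alcohol 20, to aldehyde 18 with its 2-bromoalkene arm. Cutting here, and not at a C–O or C–Br bond, keeps bromine fixed on C10 from an acyclic bromoalkene. A 1,3-diketone route would have to put bromine on the more hindered carbonyl carbon, against its natural preference. The forward reaction must bond the terminal alkene carbon C9 to the carbonyl carbon C8 and restore the C9=C10 double bond.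

Aldehyde 18 is shortened by one carbon (C8) to ester 14, through aldehyde 16 and alcohol 15. This makes C7 a carboxyl carbon and C6 its α-carbon.

In 14 the bonds C6–C1 and C6–C5 are cut. This gives the ester 12, which holds C6, C7 and the C11–C10–C9 arm, and the C1–C5 bis-electrophile 9, which holds both halogen stereocentres. The cut removes ring B and the quaternary carbon in one operation and leaves the two halogens in an acyclic fragment, where a catalyst can set them. The forward reaction must alkylate the same carbon twice, the second time to a quaternary centre next to C11, with control of C6.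

Bis-electrophile 9 goes back through iodo alcohol 8 and diol 7 to the silyl-protected bromochlorohydrin 6, and from there, by removing Br and Cl, to the Z-allylic alcohol 5. Anti addition to the Z alkene gives the pair that is trans once C1 and C4 are tied into the ring, and the allylic hydroxyl is the handle for enantiocontrol.

Alcohol 5 comes from enoate 4, which comes from ynoate 3 by cutting the C3–methyl bond. A syn conjugate methyl addition fixes the Z geometry. Ynoate 3 comes from the silyl ether 2 of but-3-yn-1-ol 1 by cutting C1–C2.

Ester 12 comes from methyl ketone 11 (C10–Br from C10=O), which comes from the commercial alkene 10 by oxidation of the vinyl group.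

**Alternatives that were turned down**

Alternative 1: Ring B is disconnected at C1–C2 and C3–C4 into the prochiral spiro-cyclobutanone A1, which carries ring A as a ketal, and the silylated propyne A2.
- Forward key step: a zerovalent nickel catalyst (Ni(cod)2 with a chiral phosphine) couples the carbonyl with the alkyne, cleaves one of the two enantiotopic ring bonds and expands the four-membered ring to cyclohexenone A3.
- For it: the quaternary C6 is set by a catalyst in the ring-forming step. On this point it is stronger than the chosen route, where C6 depends on substrate control.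
- Against it: A3 has no heteroatom in its final place. The C4 carbonyl must be removed. The C2=C3 vinylsilane must become the trans C2–Br/C3–Cl pair on the correct face, with only the remote C6 to direct it. Ring A has its oxygen at C10 and must be reworked into C8=O, C10–Br and C7=CH2.
- Comparison: the sequence after the key step is long and redox-heavy, and the halogen stereocentres have no reliable control element. The chosen route sets both halogens by catalyst control before any ring exists.

Alternative 2: Ring A is disconnected at C6–C7 into the phenolic diazoketone A4.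
- Forward key step: acid-promoted loss of nitrogen lets the para carbon attack the diazo carbon and gives spirodienone A5.
- For it: the spiro centre and a ring A with oxygen on both C8 and C10 arise in one step from an aromatic compound. This is a shorter path to the spirocycle than the eleven steps of the chosen route, and C6 is not yet stereogenic, so nothing can go wrong there at that stage.
- Against it: ring B arrives as a symmetrical dienone whose carbonyl carbon is C3. It needs C-methylation, replacement of a tertiary oxygen by chlorine with defined configuration (not stereospecific at a tertiary centre), bromination at C2 and saturation of both alkenes. The two diastereotopic enone arms must be told apart under the influence of C10 alone, and that choice also fixes C6. Bromine must also replace the oxygen on the hindered C10.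
- Comparison: control of three stereocentres is postponed, not solved. The chosen route avoids every substitution at a tertiary carbon.

Alternative 3: Ring A is disconnected at C6–C11 into the (Z)-silyl trienol ether A6, built on a terpene-derived ring B that already holds Br and Cl.
- Forward key step: a thermal disrotatory 6π-electrocyclization gives A7.
- For it: A7 holds the whole skeleton and all three halogens, ring B can come from a cheap chiral terpene, and only oxygen adjustment remains. On closeness to the target after the key step it is stronger than the chosen route.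
- Against it: the new bond joins two fully substituted termini (ring carbon C6 and the CMe2 carbon C11). The barrier will be high, and the heating needed invites loss of HCl or HBr and sigmatropic hydrogen shifts. The face of C6 is decided only by the remote C2 and C3. The oxygen ends on C7, whereas the target needs C8=O and C7=CH2, so a 1,2-carbonyl transposition follows.
- Comparison: the chosen route forms the C6 quaternary centre by enolate alkylation at low temperature, where the halides are safe, and already has C8 as the carbon that becomes the carbonyl.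

Key step: step 11

**Remarks**

- The atom numbers C1–C11 used in the text and in the names of 19–24 are those defined in the analysis.
- Assumption: the enantiomer of the Schiff-base ligand used in step 5 is the one that delivers the (2S,3S)-bromochloride; its antipode is equally accessible.

**Route**

Step 1
Reactants: 1 but-3-yn-1-ol
Product: 2 tert-butyl(but-3-yn-1-yloxy)dimethylsilane
Conditions: TBSCl, imidazole, CH2Cl2, 0 °C → rt
Reagents that add atoms: tert-butyldimethylsilyl chloride, CC(C)(C)[Si](C)(C)Cl
Why: Routine silylation of a primary alcohol; the silyl ether tolerates the acetylide, cuprate, hydride and halogenation steps and is later removed under acidic fluoride conditions that spare a bromohydrin.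

Step 2
Reactants: 2 tert-butyl(but-3-yn-1-yloxy)dimethylsilane
Product: 3 methyl 5-[(tert-butyldimethylsilyl)oxy]pent-2-ynoate
Conditions: n-BuLi, THF, −78 °C; ClCO2Me, −78 → 0 °C
Reagents that add atoms: methyl chloroformate, COC(=O)Cl
Why: Deprotonation of the terminal alkyne and C-acylation of the lithium acetylide with a chloroformate is a standard ynoate synthesis and brings in C1 at the ester level.

Step 3
Reactants: 3 methyl 5-[(tert-butyldimethylsilyl)oxy]pent-2-ynoate
Product: 4 methyl (Z)-5-[(tert-butyldimethylsilyl)oxy]-3-methylpent-2-enoate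
Conditions: Me2CuLi (from CuI and 2 MeLi), THF, −78 °C; aq NH4Cl at −78 °C
Reagents that add atoms: lithium dimethylcuprate, [Li+].C[Cu-]C
Why: Conjugate syn-carbocupration of the ynoate and cold protonation place the new methyl cis to H-2, so the C4 chain is cis to the ester (Z); keeping the alkenylcopper species at −78 °C prevents equilibration through the allenolate.

Step 4
Reactants: 4 methyl (Z)-5-[(tert-butyldimethylsilyl)oxy]-3-methylpent-2-enoate
Product: 5 (Z)-5-[(tert-butyldimethylsilyl)oxy]-3-methylpent-2-en-1-ol
Conditions: iBu2AlH (2.5 equiv), CH2Cl2, −78 °C; aq potassium sodium tartrate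
Reagents that add atoms: none
Why: 1,2-Reduction of the enoate by iBu2AlH gives the allylic alcohol without touching the Z double bond or the silyl ether.

Step 5
Reactants: 5 (Z)-5-[(tert-butyldimethylsilyl)oxy]-3-methylpent-2-en-1-ol
Product: 6 (2S,3S)-2-bromo-5-[(tert-butyldimethylsilyl)oxy]-3-chloro-3-methylpentan-1-ol
Conditions: NBS (1.1 equiv), ClTi(OiPr)3 (1.1 equiv), chiral tridentate Schiff base from a salicylaldehyde and enantiopure 2-amino-3,3-dimethyl-1,1-diphenylbutan-1-ol (20 mol%), hexanes, −20 °C
Reagents that add atoms: N-bromosuccinimide, O=C1CCC(=O)N1Br; chlorotitanium triisopropoxide, CC(C)O[Ti](Cl)(OC(C)C)OC(C)C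
Why: Catalytic enantioselective bromochlorination of an allylic alcohol: the titanium-bound alkoxide and the ligand choose the alkene face for the bromonium ion, and chloride opens it anti at the more substituted C3 (Markovnikov), so both C2 and C3 are set by the catalyst; anti addition to the Z alkene gives the pair that is trans on ring B.

Step 6
Reactants: 6 (2S,3S)-2-bromo-5-[(tert-butyldimethylsilyl)oxy]-3-chloro-3-methylpentan-1-ol
Product: 7 (2S,3S)-2-bromo-3-chloro-3-methylpentane-1,5-diol
Conditions: HF·pyridine, THF/pyridine, 0 °C → rt
Reagents that add atoms: none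
Why: Acidic fluoride cleaves the primary silyl ether; basic fluoride is avoided because a C1 alkoxide would close an epoxide onto C2–Br.

Step 7
Reactants: 7 (2S,3S)-2-bromo-3-chloro-3-methylpentane-1,5-diol
Product: 8 (2S,3S)-2-bromo-3-chloro-5-iodo-3-methylpentan-1-ol
Conditions: PPh3 (1.1 equiv), I2 (1.1 equiv), imidazole (1.5 equiv), CH2Cl2, −20 → 0 °C
Reagents that add atoms: iodine, II
Why: Appel iodination; the C5 hydroxyl is an unhindered primary alcohol, whereas displacement at C1 is retarded by the β-bromine and the β-branching, so one equivalent of reagent at low temperature should iodinate C5 selectively, and diol, mono-iodide and di-iodide differ enough in polarity to be separated.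

Step 8
Reactants: 8 (2S,3S)-2-bromo-3-chloro-5-iodo-3-methylpentan-1-ol
Product: 9 (2S,3S)-2-bromo-3-chloro-5-iodo-3-methylpentyl trifluoromethanesulfonate
Conditions: Tf2O, 2,6-lutidine, CH2Cl2, −78 °C; cold work-up, used at once
Reagents that add atoms: trifluoromethanesulfonic anhydride, O=S(=O)(OS(=O)(=O)C(F)(F)F)C(F)(F)F
Why: Triflation of the remaining hindered primary alcohol with a hindered pyridine base; the β-bromine deactivates the triflate enough for a rapid cold filtration through silica.

Step 9
Reactants: 10 methyl 3,3-dimethylpent-4-enoate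
Product: 11 methyl 3,3-dimethyl-4-oxopentanoate
Conditions: PdCl2 (10 mol%), CuCl (50 mol%), O2 (1 atm), DMF/H2O 7:1, rt → 40 °C
Reagents that add atoms: water, O
Why: Tsuji–Wacker oxidation of the terminal alkene; Markovnikov attack of water gives the methyl ketone, and the quaternary neighbour slows the reaction but does not divert it.

Step 10
Reactants: 11 methyl 3,3-dimethyl-4-oxopentanoate
Product: 12 methyl 4-bromo-3,3-dimethylpent-4-enoate
Conditions: P(OPh)3, Br2, Et3N, CH2Cl2, −60 °C → reflux
Reagents that add atoms: bromine, BrBr
Why: Conversion of an enolizable ketone into a vinyl bromide with the triphenyl phosphite–bromine adduct and Et3N; only the methyl side can enolize, so the 2-bromo-1-alkene forms regiospecifically, and the conditions avoid the ketone enolate that would undergo Dieckmann-type closure onto the ester.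

Step 11
Reactants: 12 methyl 4-bromo-3,3-dimethylpent-4-enoate; 9 (2S,3S)-2-bromo-3-chloro-5-iodo-3-methylpentyl trifluoromethanesulfonate
Product: 14 methyl (1R,3S,4S)-3-bromo-1-(3-bromo-2-methylbut-3-en-2-yl)-4-chloro-4-methylcyclohexane-1-carboxylate, via mono-alkylated iodo ester 13 (not isolated)
Conditions: LiN(iPr)2 (1.05 equiv), THF, −78 °C; 9, −78 → −40 °C; then LiN(iPr)2 (1.3 equiv), DMPU, −78 → −20 °C
Reagents that add atoms: none
Why: This is a spiroannulation by double alkylation of an ester enolate with a 1,5-bis-electrophile, a known way to make cyclohexanes with a quaternary carbon. The lithium enolate of 12 first displaces the C1 triflate of 9 in an intermolecular SN2 reaction (C6–C1); triflate is needed because C1 is β-branched and β-brominated, and the competing E2 loss of triflic acid across C1–C2 is held back at −78 to −40 °C. A second equivalent of base then forms the fully substituted enolate of 13, which closes ring B by a 6-exo-tet displacement of the primary C5 iodide (C6–C5) and creates the quaternary C6 next to C11. C6 is the only new stereocentre and is set under substrate control in a chair transition state with C2–Br and C3–Cl equatorial, the tert-alkyl arm (C11) equatorial and the planar enolate carbon C7 axial, which puts C11 cis to C2–Br. The other diastereomer would need either the tert-alkyl arm axial or bromine syn-axial to C7. The step also needs chemoselectivity: 3-exo-tet attack of the enolate of 13 on C2–Br is disfavoured because C2 is secondary and flanked by the fully substituted C3, and the vinyl bromide and tertiary chloride do not react with amide bases at these temperatures. C2 and C3 are not touched, so their configuration is carried through unchanged.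

Step 12
Reactants: 14 methyl (1R,3S,4S)-3-bromo-1-(3-bromo-2-methylbut-3-en-2-yl)-4-chloro-4-methylcyclohexane-1-carboxylate
Product: 15 [(1R,3S,4S)-3-bromo-1-(3-bromo-2-methylbut-3-en-2-yl)-4-chloro-4-methylcyclohexyl]methanol
Conditions: iBu2AlH (3 equiv), CH2Cl2, −78 → 0 °C; aq potassium sodium tartrate
Reagents that add atoms: none
Why: iBu2AlH reduces the hindered neopentyl ester to the primary alcohol and leaves alkyl halides and the vinyl bromide untouched at or below 0 °C.

Step 13
Reactants: 15 [(1R,3S,4S)-3-bromo-1-(3-bromo-2-methylbut-3-en-2-yl)-4-chloro-4-methylcyclohexyl]methanol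
Product: 16 (1R,3S,4S)-3-bromo-1-(3-bromo-2-methylbut-3-en-2-yl)-4-chloro-4-methylcyclohexane-1-carbaldehyde
Conditions: Dess–Martin periodinane, CH2Cl2, 0 °C → rt
Reagents that add atoms: none
Why: Dess–Martin oxidation of a neopentyl primary alcohol to a non-enolizable aldehyde under neutral conditions.

Step 14
Reactants: 16 (1R,3S,4S)-3-bromo-1-(3-bromo-2-methylbut-3-en-2-yl)-4-chloro-4-methylcyclohexane-1-carbaldehyde
Product: 17 (1S,2S,4S)-2-bromo-4-(3-bromo-2-methylbut-3-en-2-yl)-1-chloro-4-(2-methoxyethenyl)-1-methylcyclohexane (E/Z mixture)
Conditions: Ph3P(CH2OMe)Cl, KN(SiMe3)2, THF, 0 °C; then 16, 0 °C → rt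
Reagents that add atoms: (methoxymethyl)triphenylphosphonium chloride, COC[P+](c1ccccc1)(c1ccccc1)c1ccccc1.[Cl-]
Why: Wittig methoxymethylenation, the standard one-carbon homologation of hindered aldehydes with a small, reactive ylide; the aldehyde cannot enolize, and a small excess of ylide at 0 °C limits E2 on ring B.

Step 15
Reactants: 17 (1S,2S,4S)-2-bromo-4-(3-bromo-2-methylbut-3-en-2-yl)-1-chloro-4-(2-methoxyethenyl)-1-methylcyclohexane
Product: 18 2-[(1R,3S,4S)-3-bromo-1-(3-bromo-2-methylbut-3-en-2-yl)-4-chloro-4-methylcyclohexyl]acetaldehyde
Conditions: 2 M aq HCl, THF, rt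
Reagents that add atoms: water, O
Why: Acid hydrolysis of the enol ether releases the homologated aldehyde (C7H2–C8HO); the vinyl bromide and the alkyl halides are inert to dilute aqueous acid at room temperature.

Step 16
Reactants: 18 2-[(1R,3S,4S)-3-bromo-1-(3-bromo-2-methylbut-3-en-2-yl)-4-chloro-4-methylcyclohexyl]acetaldehyde
Product: 20 (2S,3S,6R)-2,10-dibromo-3-chloro-3,11,11-trimethylspiro[5.5]undec-9-en-8-ol (C8 epimers), via trimethylsilyl ether 19 (not isolated)
Conditions: Me3SiOTf (1.5 equiv), 2,6-di-tert-butyl-4-methylpyridine (2 equiv), CH2Cl2, −78 → −30 °C; then 1 M aq HCl, THF, 0 °C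
Reagents that add atoms: none
Why: Proposed new method: a silyl-triflate-promoted Prins cyclization of an aldehyde onto a 2-bromo-1-alkene, ended by proton loss; O-silylation turns C8 into a silyloxycarbenium ion, the terminal alkene carbon C9 attacks it through a six-membered chair (C8–C9 formed, Markovnikov cation at C10 stabilized by the bromine lone pair), and because C11 is quaternary the hindered pyridine can only remove a C9 proton, which restores the vinyl bromide as C9=C10 and gives silyl ether 19; triflate is the only counter-ion, so no halide can be transferred to C10; the closest known reaction types are Prins cyclizations of vinyl halides with oxocarbenium ions and Lewis-acid carbonyl–ene cyclizations; the new C8 stereocentre does not matter because it is oxidized in the next step.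

Step 17
Reactants: 20 (2S,3S,6R)-2,10-dibromo-3-chloro-3,11,11-trimethylspiro[5.5]undec-9-en-8-ol
Product: 21 (2S,3S,6R)-2,10-dibromo-3-chloro-3,11,11-trimethylspiro[5.5]undec-9-en-8-one
Conditions: Dess–Martin periodinane, CH2Cl2, rt
Reagents that add atoms: none
Why: Dess–Martin oxidation of the secondary allylic alcohol gives the β-bromoenone and removes the C8 stereocentre.

Step 18
Reactants: 21 (2S,3S,6R)-2,10-dibromo-3-chloro-3,11,11-trimethylspiro[5.5]undec-9-en-8-one
Product: 24 (2S,3S,6S)-2,10-dibromo-3-chloro-3,11,11-trimethyl-7-methylidenespiro[5.5]undec-9-en-8-one, via Mannich base 22 (not isolated), via trimethylammonium iodide 23 (not isolated)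
Conditions: LiN(SiMe3)2, THF, −78 °C; CH2=NMe2 I (Eschenmoser's salt), −78 °C → rt; MeI, CH2Cl2, rt; aq NaHCO3, rt
Reagents that add atoms: N,N-dimethylmethyleneiminium iodide (Eschenmoser's salt), C=[N+](C)C.[I-]
Why: α′-Deprotonation at C7 (the only enolizable position, since C9 is vinylic and C11 quaternary), Mannich reaction with Eschenmoser's salt, N-methylation and base-induced β-elimination of trimethylamine give the exocyclic enone; the hindered amide base should not add to the β-bromoenone at −78 °C.

**Compound list**

1 | but-3-yn-1-ol | C#CCCO | starting material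
2 | tert-butyl(but-3-yn-1-yloxy)dimethylsilane | C#CCCO[Si](C)(C)C(C)(C)C | intermediate
3 | methyl 5-[(tert-butyldimethylsilyl)oxy]pent-2-ynoate | COC(=O)C#CCCO[Si](C)(C)C(C)(C)C | intermediate
4 | methyl (Z)-5-[(tert-butyldimethylsilyl)oxy]-3-methylpent-2-enoate | COC(=O)/C=C(C)\CCO[Si](C)(C)C(C)(C)C | intermediate
5 | (Z)-5-[(tert-butyldimethylsilyl)oxy]-3-methylpent-2-en-1-ol | OC/C=C(C)\CCO[Si](C)(C)C(C)(C)C | intermediate
6 | (2S,3S)-2-bromo-5-[(tert-butyldimethylsilyl)oxy]-3-chloro-3-methylpentan-1-ol | CC(C)(C)[Si](C)(C)OCC[C@](C)(Cl)[C@@H](Br)CO | intermediate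
7 | (2S,3S)-2-bromo-3-chloro-3-methylpentane-1,5-diol | OCC[C@](C)(Cl)[C@@H](Br)CO | intermediate
8 | (2S,3S)-2-bromo-3-chloro-5-iodo-3-methylpentan-1-ol | ICC[C@](C)(Cl)[C@@H](Br)CO | intermediate
9 | (2S,3S)-2-bromo-3-chloro-5-iodo-3-methylpentyl trifluoromethanesulfonate | ICC[C@](C)(Cl)[C@@H](Br)COS(=O)(=O)C(F)(F)F | intermediate
10 | methyl 3,3-dimethylpent-4-enoate | COC(=O)CC(C)(C)C=C | starting material
11 | methyl 3,3-dimethyl-4-oxopentanoate | COC(=O)CC(C)(C)C(C)=O | intermediate
12 | methyl 4-bromo-3,3-dimethylpent-4-enoate | C=C(Br)C(C)(C)CC(=O)OC | intermediate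
13 | methyl (4S,5S)-4-bromo-2-(3-bromo-2-methylbut-3-en-2-yl)-5-chloro-7-iodo-5-methylheptanoate (C2 epimers) | ICC[C@](C)(Cl)[C@@H](Br)CC(C(=O)OC)C(C)(C)C(Br)=C | intermediate
14 | methyl (1R,3S,4S)-3-bromo-1-(3-bromo-2-methylbut-3-en-2-yl)-4-chloro-4-methylcyclohexane-1-carboxylate | C=C(Br)C(C)(C)[C@@]1(C(=O)OC)CC[C@](C)(Cl)[C@@H](Br)C1 | intermediate
15 | [(1R,3S,4S)-3-bromo-1-(3-bromo-2-methylbut-3-en-2-yl)-4-chloro-4-methylcyclohexyl]methanol | C=C(Br)C(C)(C)[C@@]1(CO)CC[C@](C)(Cl)[C@@H](Br)C1 | intermediate
16 | (1R,3S,4S)-3-bromo-1-(3-bromo-2-methylbut-3-en-2-yl)-4-chloro-4-methylcyclohexane-1-carbaldehyde | C=C(Br)C(C)(C)[C@@]1(C=O)CC[C@](C)(Cl)[C@@H](Br)C1 | intermediate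
17 | (1S,2S,4S)-2-bromo-4-(3-bromo-2-methylbut-3-en-2-yl)-1-chloro-4-(2-methoxyethenyl)-1-methylcyclohexane (E/Z mixture) | C=C(Br)C(C)(C)[C@@]1(C=COC)CC[C@](C)(Cl)[C@@H](Br)C1 | intermediate
18 | 2-[(1R,3S,4S)-3-bromo-1-(3-bromo-2-methylbut-3-en-2-yl)-4-chloro-4-methylcyclohexyl]acetaldehyde | C=C(Br)C(C)(C)[C@@]1(CC=O)CC[C@](C)(Cl)[C@@H](Br)C1 | intermediate
19 | {[(2S,3S,6R)-2,10-dibromo-3-chloro-3,11,11-trimethylspiro[5.5]undec-9-en-8-yl]oxy}trimethylsilane (C8 epimers) | C[Si](C)(C)OC1C=C(Br)C(C)(C)[C@@]2(C1)CC[C@](C)(Cl)[C@@H](Br)C2 | intermediate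
20 | (2S,3S,6R)-2,10-dibromo-3-chloro-3,11,11-trimethylspiro[5.5]undec-9-en-8-ol (C8 epimers) | OC1C=C(Br)C(C)(C)[C@@]2(C1)CC[C@](C)(Cl)[C@@H](Br)C2 | intermediate
21 | (2S,3S,6R)-2,10-dibromo-3-chloro-3,11,11-trimethylspiro[5.5]undec-9-en-8-one | O=C1C=C(Br)C(C)(C)[C@@]2(C1)CC[C@](C)(Cl)[C@@H](Br)C2 | intermediate
22 | (2S,3S,6S)-2,10-dibromo-3-chloro-7-[(dimethylamino)methyl]-3,11,11-trimethylspiro[5.5]undec-9-en-8-one (C7 epimers) | CN(C)CC1C(=O)C=C(Br)C(C)(C)[C@]12CC[C@](C)(Cl)[C@@H](Br)C2 | intermediate
23 | {[(2S,3S,6S)-2,10-dibromo-3-chloro-3,11,11-trimethyl-8-oxospiro[5.5]undec-9-en-7-yl]methyl}trimethylammonium iodide (C7 epimers) | C[N+](C)(C)CC1C(=O)C=C(Br)C(C)(C)[C@]12CC[C@](C)(Cl)[C@@H](Br)C2.[I-] | intermediate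
24 | (2S,3S,6S)-2,10-dibromo-3-chloro-3,11,11-trimethyl-7-methylidenespiro[5.5]undec-9-en-8-one | C=C1C(=O)C=C(Br)C(C)(C)[C@]12CC[C@](C)(Cl)[C@@H](Br)C2 | target

**Step count and least certain steps**

Total: 18 steps. Longest linear sequence: 16 steps (steps 1–8 and 11–18). The ester branch (steps 9–10) joins at step 11.

Step 16 (the proposed method). The most likely failures are:
- too slow an attack by the electron-poor bromoalkene, so that O-silyl enol ether formation or self-condensation of the aldehyde takes over;
- a 1,2-methyl shift from C11 to the C10 cation;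
- ionization of the tertiary chloride by the silyl triflate.

The fallback uses known chemistry. It sets out from 18, which is oxidized (NaClO2, NaH2PO4, 2-methylbut-2-ene) to 2-[(1R,3S,4S)-3-bromo-1-(3-bromo-2-methylbut-3-en-2-yl)-4-chloro-4-methylcyclohexyl]acetic acid F1. 1-Bromo-N,N,2-trimethylprop-1-en-1-amine converts this into the acid bromide F2. SnBr4 in CH2Cl2 at −78 °C then brings about the classical Lewis-acid acylation of a vinyl halide by an acyl halide, here intramolecular at C9 with bromide capture at C10, to give the β,β-dibromo ketone F3. Et3N removes HBr by an E1cB elimination. The fallback returns to the route at 21 and bypasses 20.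

Step 11 (key step). The most likely failures are:
- slow second deprotonation at the congested α-carbon of 13, leaving time for base to attack the halides;
- elimination of triflic acid from 9 in the first alkylation;
- 3-exo closure of the second enolate onto C2–Br;
- poor facial selectivity at C6.

The fallback separates the two bond formations and reverses their order. It sets out from 8, which is silylated (Et3SiCl, imidazole) to the triethylsilyl ether F4. The lithium enolate of 12 is alkylated with the unhindered C5 iodide of F4 (THF/DMPU) to give the open-chain ester F5. HF·pyridine frees the C1 alcohol F6, and Tf2O/2,6-lutidine gives the triflate F7. KN(SiMe3)2 at −78 °C then closes ring B by a 6-exo-tet displacement at C1, where no bromide sits γ to the enolate. The fallback returns at 14.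

Step 5. The most likely failure is lower enantioselectivity or regioselectivity than hoped for on this Z-trisubstituted substrate with a homoallylic silyl ether. The fallback sets out from 5. Racemic anti-bromochlorination (NBS, Et4NCl, CH2Cl2) gives 6 together with its (2R,3R) enantiomer F8. Esterification with (S)-2-methoxy-2-phenylacetic acid (DCC, DMAP) gives the diastereomeric esters F9 (from 6) and F10 (from F8), which are separated by chromatography. iBu2AlH at −78 °C cleaves F9, and the fallback returns at 6.

Step 7. The most likely failure is incomplete discrimination between the two primary hydroxyls, which leads to double iodination or consumes the reagent at C1. The fallback sets out from 6, which is acetylated (Ac2O, pyridine) to the acetate F11. HF·pyridine gives the hydroxy acetate F12, and PPh3/I2/imidazole gives the iodo acetate F13. iBu2AlH at −78 °C removes the acetyl group without forming a free alkoxide under basic conditions, and the fallback returns at 8.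

Step 14. The most likely failures are sluggish addition of the ylide to the doubly neopentyl aldehyde and base-induced elimination on ring B on long exposure. The fallback sets out from 16. Dimethyl (1-diazo-2-oxopropyl)phosphonate with K2CO3 in MeOH (Seyferth–Gilbert homologation) gives the terminal alkyne F14. Hydroboration with dicyclohexylborane and oxidation with NaBO3 give the anti-Markovnikov aldehyde, and the fallback returns at 18.

**Further compounds**

F1 | step 16 | 2-[(1R,3S,4S)-3-bromo-1-(3-bromo-2-methylbut-3-en-2-yl)-4-chloro-4-methylcyclohexyl]acetic acid | C=C(Br)C(C)(C)[C@@]1(CC(=O)O)CC[C@](C)(Cl)[C@@H](Br)C1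
F2 | step 16 | 2-[(1S,3S,4S)-3-bromo-1-(3-bromo-2-methylbut-3-en-2-yl)-4-chloro-4-methylcyclohexyl]acetyl bromide | C=C(Br)C(C)(C)[C@@]1(CC(=O)Br)CC[C@](C)(Cl)[C@@H](Br)C1
F3 | step 16 | (2S,3S,6R)-2,10,10-tribromo-3-chloro-3,11,11-trimethylspiro[5.5]undecan-8-one | O=C1CC(Br)(Br)C(C)(C)[C@@]2(C1)CC[C@](C)(Cl)[C@@H](Br)C2
F4 | step 11 | {[(2S,3S)-2-bromo-3-chloro-5-iodo-3-methylpentyl]oxy}triethylsilane | ICC[C@](C)(Cl)[C@@H](Br)CO[Si](CC)(CC)CC
F5 | step 11 | methyl (5S,6S)-6-bromo-2-(3-bromo-2-methylbut-3-en-2-yl)-5-chloro-5-methyl-7-[(triethylsilyl)oxy]heptanoate (C2 epimers) | C=C(Br)C(C)(C)C(C(=O)OC)CC[C@](C)(Cl)[C@@H](Br)CO[Si](CC)(CC)CC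
F6 | step 11 | methyl (5S,6S)-6-bromo-2-(3-bromo-2-methylbut-3-en-2-yl)-5-chloro-7-hydroxy-5-methylheptanoate (C2 epimers) | C=C(Br)C(C)(C)C(C(=O)OC)CC[C@](C)(Cl)[C@@H](Br)CO
F7 | step 11 | methyl (5S,6S)-6-bromo-2-(3-bromo-2-methylbut-3-en-2-yl)-5-chloro-5-methyl-7-{[(trifluoromethyl)sulfonyl]oxy}heptanoate (C2 epimers) | C=C(Br)C(C)(C)C(C(=O)OC)CC[C@](C)(Cl)[C@@H](Br)COS(=O)(=O)C(F)(F)F
F8 | step 5 | (2R,3R)-2-bromo-5-[(tert-butyldimethylsilyl)oxy]-3-chloro-3-methylpentan-1-ol | CC(C)(C)[Si](C)(C)OCC[C@@](C)(Cl)[C@H](Br)CO
F9 | step 5 | (2S,3S)-2-bromo-5-[(tert-butyldimethylsilyl)oxy]-3-chloro-3-methylpentyl (S)-2-methoxy-2-phenylacetate | CC(C)(C)[Si](C)(C)OCC[C@](C)(Cl)[C@@H](Br)COC(=O)[C@@H](OC)c1ccccc1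
F10 | step 5 | (2R,3R)-2-bromo-5-[(tert-butyldimethylsilyl)oxy]-3-chloro-3-methylpentyl (S)-2-methoxy-2-phenylacetate | CC(C)(C)[Si](C)(C)OCC[C@@](C)(Cl)[C@H](Br)COC(=O)[C@@H](OC)c1ccccc1
F11 | step 7 | (2S,3S)-2-bromo-5-[(tert-butyldimethylsilyl)oxy]-3-chloro-3-methylpentyl acetate | CC(C)(C)[Si](C)(C)OCC[C@](C)(Cl)[C@@H](Br)COC(C)=O
F12 | step 7 | (2S,3S)-2-bromo-3-chloro-5-hydroxy-3-methylpentyl acetate | OCC[C@](C)(Cl)[C@@H](Br)COC(C)=O
F13 | step 7 | (2S,3S)-2-bromo-3-chloro-5-iodo-3-methylpentyl acetate | ICC[C@](C)(Cl)[C@@H](Br)COC(C)=O
F14 | step 14 | (1S,2S,4S)-2-bromo-4-(3-bromo-2-methylbut-3-en-2-yl)-1-chloro-4-ethynyl-1-methylcyclohexane | C=C(Br)C(C)(C)[C@@]1(C#C)CC[C@](C)(Cl)[C@@H](Br)C1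
A1 | alternative 1 | 6,6-(ethylenedioxy)-5,5-dimethylspiro[3.5]nonan-2-one | O=C1CC2(C1)CCCC1(OCCO1)C2(C)C
A2 | alternative 1 | trimethyl(prop-1-yn-1-yl)silane | CC#C[Si](C)(C)C
A3 | alternative 1 | (6S)-10,10-(ethylenedioxy)-3,11,11-trimethyl-2-(trimethylsilyl)spiro[5.5]undec-2-en-4-one | CC1=C([Si](C)(C)C)C[C@@]2(CC1=O)CCCC1(OCCO1)C2(C)C
A4 | alternative 2 | 4-[(tert-butyldimethylsilyl)oxy]-1-diazo-5-(4-hydroxyphenyl)-5-methylhexan-2-one | [N-]=[N+]=CC(=O)CC(O[Si](C)(C)C(C)(C)C)C(C)(C)c1ccc(O)cc1
A5 | alternative 2 | 10-[(tert-butyldimethylsilyl)oxy]-11,11-dimethylspiro[5.5]undeca-1,4-diene-3,8-dione | O=C1C=CC2(C=C1)CC(=O)CC(O[Si](C)(C)C(C)(C)C)C2(C)C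
A6 | alternative 3 | tert-butyl({(2Z)-4-bromo-1-[(3S,4S)-3-bromo-4-chloro-4-methylcyclohexylidene]-5-methylhexa-2,4-dien-1-yl}oxy)dimethylsilane | CC(C)=C(Br)/C=C\C(O[Si](C)(C)C(C)(C)C)=C1CC[C@](C)(Cl)[C@@H](Br)C1
A7 | alternative 3 | tert-butyl{[(2S,3S,6R)-2,10-dibromo-3-chloro-3,11,11-trimethylspiro[5.5]undeca-7,9-dien-7-yl]oxy}dimethylsilane | CC(C)(C)[Si](C)(C)OC1=CC=C(Br)C(C)(C)[C@]12CC[C@](C)(Cl)[C@@H](Br)C2
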